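## Retrosynthetic overview

1. The tetronic acid ring is the only ring built and is formed last: terminal alkyne 12 and monomethyl methylmalonate 13 are joined by a ring C–O bond (carboxylate O to the alkyne terminus, setting the Z-ylidene) followed by C4–C5 acylation. Both furans are bought in as furan-3-ylmethanol 1.
2. Alkyne 12 comes from aldehyde 11 by one-carbon homologation, and 11 from alcohol 10.
3. The bis(furyl)methane C–C bond comes from C5–H borylation of the 3-alkylfuran 8 and Suzuki coupling with 3-(chloromethyl)furan 2.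
4. The furan–CH2–CH2 bond comes from 3-furylmethyl Grignard 6 and allylic acetate 5; the (E)-trisubstituted alkene is carried intact from geranyl acetate 3.
5. The methyl stereocentre comes from hydroxyl-directed asymmetric hydrogenation of 8-hydroxygeranyl acetate 4, made from 3 by allylic oxidation.

Assumption: the target is made exactly as drawn (4-hydroxy enol tautomer, Z-ylidene, E-alkene, R-methyl centre); the side chain is numbered from the ylidene carbon (C1), so the stereocentre is C2.

## Route

Step 1
Reactants: 1 furan-3-ylmethanol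
Product: 2 3-(chloromethyl)furan
Conditions: SOCl2, pyridine, Et2O, 0 °C; used as a cold solution
Reagents that add atoms: thionyl chloride, O=S(Cl)Cl
Why: Chlorodehydroxylation of a primary furylmethyl alcohol through its chlorosulfite, buffered by pyridine so the acid-sensitive furan survives.

Step 2
Reactants: 3 geranyl acetate
Product: 4 (2E,6E)-8-hydroxy-3,7-dimethylocta-2,6-dien-1-yl acetate
Conditions: SeO2 (cat.), t-BuOOH, salicylic acid (cat.), CH2Cl2, 25 °C
Reagents that add atoms: tert-butyl hydroperoxide, CC(C)(C)OO (terminal source of the new oxygen); selenium dioxide, O=[Se]=O (catalytic oxygen carrier)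
Why: Catalytic SeO2 allylic oxidation (ene reaction, then [2,3]-sigmatropic shift) hydroxylates the (E)-methyl of the electron-rich terminal alkene, while the alkene deactivated by the allylic acetate is left alone.

Step 3
Reactants: 4 (2E,6E)-8-hydroxy-3,7-dimethylocta-2,6-dien-1-yl acetate
Product: 5 (2E,7R)-8-hydroxy-3,7-dimethyloct-2-en-1-yl acetate
Conditions: Ru(OAc)2[(R)-BINAP] (1 mol%), H2 (40 atm), MeOH, 20 °C
Reagents that add atoms: none
Why: Noyori hydroxyl-directed asymmetric hydrogenation reduces only the alkene of the free allylic alcohol, which binds ruthenium through its OH; the (R)-BINAP ligand is chosen by the facial sense of the geraniol-to-citronellol reduction to give the (R)-methyl centre, and the allylic acetate alkene is untouched.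

Step 4
Reactants: 5 (2E,7R)-8-hydroxy-3,7-dimethyloct-2-en-1-yl acetate; 2 3-(chloromethyl)furan
Product: 8 (2R,6E)-9-(furan-3-yl)-2,6-dimethylnon-6-en-1-ol, via (furan-3-ylmethyl)magnesium chloride 6 (not isolated), via chloromagnesium (2R,6E)-8-acetoxy-2,6-dimethyloct-6-en-1-olate 7 (not isolated)
Conditions: 2, Mg, THF, 0 °C; then 5, Li2CuCl4 (5 mol%), THF, −30 → 0 °C (2.3 equiv of 6, fast addition)
Reagents that add atoms: none
Why: Copper-catalysed Grignard cross-coupling with a primary allylic acetate (Fouquet–Schlosser-type SN2 substitution with retention of the E geometry), the established way to join 3-furylmethyl Grignard reagents to geranyl-type electrophiles; the first equivalent of 6 only deprotonates the hydroxyl and the stereocentre is remote.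

Step 5
Reactants: 8 (2R,6E)-9-(furan-3-yl)-2,6-dimethylnon-6-en-1-ol; 2 3-(chloromethyl)furan
Product: 10 (2R,6E)-9-[5-(furan-3-ylmethyl)furan-3-yl]-2,6-dimethylnon-6-en-1-ol, via O-boryl furan-2-ylboronate 9 (not isolated)
Conditions: [Ir(OMe)(cod)]2 (1.5 mol%), dtbpy (3 mol%), HBpin (2.3 equiv), THF, 25 °C; volatiles off; Pd(OAc)2 (3 mol%), SPhos (6 mol%), 2 (1.4 equiv), aq K3PO4, THF, 45 °C
Reagents that add atoms: none
Why: One-pot iridium-catalysed C–H borylation and Suzuki–Miyaura coupling: borylation of a 3-alkylfuran is sterically steered to the unhindered α-position C5, and the 2-furyl boronate couples with the benzylic-type chloride 2 at zerovalent palladium to give the bis(furyl)methane, the O-boryl group being hydrolysed by the aqueous base.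

Step 6
Reactants: 10 (2R,6E)-9-[5-(furan-3-ylmethyl)furan-3-yl]-2,6-dimethylnon-6-en-1-ol
Product: 11 (2R,6E)-9-[5-(furan-3-ylmethyl)furan-3-yl]-2,6-dimethylnon-6-enal
Conditions: Dess–Martin periodinane, pyridine, CH2Cl2, 0 → 25 °C; aldehyde used crude at once
Reagents that add atoms: none
Why: Dess–Martin oxidation of a primary alcohol under buffered, non-enolising conditions preserves the α-methyl stereocentre, the furans and the alkene.

Step 7
Reactants: 11 (2R,6E)-9-[5-(furan-3-ylmethyl)furan-3-yl]-2,6-dimethylnon-6-enal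
Product: 12 4-[(3E,8R)-4,8-dimethyldec-3-en-9-yn-1-yl]-2-(furan-3-ylmethyl)furan
Conditions: dimethyl (1-diazo-2-oxopropyl)phosphonate, K2CO3, MeOH, 0 → 25 °C
Reagents that add atoms: dimethyl (1-diazo-2-oxopropyl)phosphonate, COP(=O)(OC)C(=[N+]=[N-])C(C)=O
Why: Ohira–Bestmann (Seyferth–Gilbert) homologation, in which the diazomethylphosphonate anion made in the flask adds to the aldehyde and loss of phosphate and N2 with a 1,2-hydride shift gives the terminal alkyne; at 0 °C homologation outruns α-epimerisation.

Step 8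
Reactants: 12 4-[(3E,8R)-4,8-dimethyldec-3-en-9-yn-1-yl]-2-(furan-3-ylmethyl)furan; 13 3-methoxy-2-methyl-3-oxopropanoic acid (monomethyl methylmalonate, racemic)
Product: 15 (5Z)-5-[(2R,6E)-9-[5-(furan-3-ylmethyl)furan-3-yl]-2,6-dimethylnon-6-en-1-ylidene]-4-hydroxy-3-methylfuran-2(5H)-one, via cesium 3-methoxy-2-methyl-3-oxopropanoate 14 (not isolated)
Conditions: 13 (1.5 equiv), Cs2CO3 (0.75 equiv), 4 Å MS, 1,4-dioxane, 25 °C; then 12, [Rh(cod)Cl]2 (2.5 mol%), 2-[(diphenylphosphino)methyl]pyridine (6 mol%), 90 °C; 1 M HCl work-up, 0 °C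
Reagents that add atoms: none
Why: Proposed new method: a monovalent rhodium catalyst with a P,N ligand turns the terminal alkyne into a rhodium vinylidene, and the carboxylate oxygen of 14 adds to the vinylidene α-carbon (anti-Markovnikov, Z-selective C–O bond formation, which makes the ring O–C5 bond); the resulting (Z)-alkenylrhodium is not protonated, because the carboxylate salt is used without free acid, but adds 5-exo to the tethered methyl ester and expels methoxide, and the 2,4-dione so formed enolises to the (Z)-ylidene tetronic acid with the propargylic stereocentre never touched; the closest known reaction types are the rhodium- and ruthenium-catalysed anti-Markovnikov addition of carboxylic acids to terminal alkynes giving (Z)-enol esters and the intramolecular acylation of esters by alkenylrhodium species.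

## Compound list

1 | furan-3-ylmethanol | OCc1ccoc1 | starting material
2 | 3-(chloromethyl)furan | ClCc1ccoc1 | intermediate
3 | geranyl acetate, (2E)-3,7-dimethylocta-2,6-dien-1-yl acetate | CC(C)=CCC/C(C)=C/COC(C)=O | starting material
4 | (2E,6E)-8-hydroxy-3,7-dimethylocta-2,6-dien-1-yl acetate | OC/C(C)=C/CC/C(C)=C/COC(C)=O | intermediate
5 | (2E,7R)-8-hydroxy-3,7-dimethyloct-2-en-1-yl acetate | OC[C@H](C)CCC/C(C)=C/COC(C)=O | intermediate
6 | (furan-3-ylmethyl)magnesium chloride | Cl[Mg]Cc1ccoc1 | intermediate
7 | chloromagnesium (2R,6E)-8-acetoxy-2,6-dimethyloct-6-en-1-olate | Cl[Mg]OC[C@H](C)CCC/C(C)=C/COC(C)=O | intermediate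
8 | (2R,6E)-9-(furan-3-yl)-2,6-dimethylnon-6-en-1-ol | OC[C@H](C)CCC/C(C)=C/CCc1ccoc1 | intermediate
9 | 2-[4-[(3E,8R)-4,8-dimethyl-9-[(4,4,5,5-tetramethyl-1,3,2-dioxaborolan-2-yl)oxy]non-3-en-1-yl]furan-2-yl]-4,4,5,5-tetramethyl-1,3,2-dioxaborolane | CC1(C)OB(OC[C@H](C)CCC/C(C)=C/CCc2coc(B3OC(C)(C)C(C)(C)O3)c2)OC1(C)C | intermediate
10 | (2R,6E)-9-[5-(furan-3-ylmethyl)furan-3-yl]-2,6-dimethylnon-6-en-1-ol | OC[C@H](C)CCC/C(C)=C/CCc1coc(Cc2ccoc2)c1 | intermediate
11 | (2R,6E)-9-[5-(furan-3-ylmethyl)furan-3-yl]-2,6-dimethylnon-6-enal | O=C[C@H](C)CCC/C(C)=C/CCc1coc(Cc2ccoc2)c1 | intermediate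
12 | 4-[(3E,8R)-4,8-dimethyldec-3-en-9-yn-1-yl]-2-(furan-3-ylmethyl)furan | C#C[C@H](C)CCC/C(C)=C/CCc1coc(Cc2ccoc2)c1 | intermediate
13 | 3-methoxy-2-methyl-3-oxopropanoic acid (monomethyl methylmalonate) | COC(=O)C(C)C(=O)O | starting material
14 | cesium 3-methoxy-2-methyl-3-oxopropanoate | [Cs+].COC(=O)C(C)C(=O)[O-] | intermediate
15 | (5Z)-5-[(2R,6E)-9-[5-(furan-3-ylmethyl)furan-3-yl]-2,6-dimethylnon-6-en-1-ylidene]-4-hydroxy-3-methylfuran-2(5H)-one | CC1=C(O)/C(=C/[C@H](C)CCC/C(C)=C/CCc2coc(Cc3ccoc3)c2)OC1=O | target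

## Step count and risk

Total step count: 8. Longest linear sequence: 7 steps (3 to 15, steps 2 to 8).

**Step 8 (the proposed new annulation).** The alkenylrhodium may be protonated to the open (Z)-enol ester instead of acylating, and Markovnikov addition or alkyne dimerisation can compete. The fallback uses known chemistry, sets out from 12 and comes back at 15. Acyl Sonogashira coupling of 12 with propanoyl chloride (PdCl2(PPh3)2, CuI, Et3N, THF, 25 °C) gives the ynone (6R,10E)-13-[5-(furan-3-ylmethyl)furan-3-yl]-6,10-dimethyltridec-10-en-4-yn-3-one F1. Silver-catalysed CO2 incorporation (AgOAc 10 mol%, DBU, CO2 1 MPa, MeCN, 25 °C, then dilute HCl) carboxylates the ethyl ketone at its α-carbon, and the carboxylate closes 5-exo-dig onto the silver-activated alkyne to give the (Z)-tetronic acid 15. The point to watch there is the base-exposed γ-stereocentre, so the ee of 15 is checked.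

**Step 3 (asymmetric hydrogenation).** 2-Methyl-substituted allylic alcohols can give lower ee than geraniol-type substrates with Ru–BINAP, and the ligand sense rests on analogy. The fallback sets out from 4 and comes back at 5, moving the stereo-defining reduction to a carboxylate-directed substrate of the tiglic acid class. MnO2 (CH2Cl2) gives (2E,6E)-8-acetoxy-2,6-dimethylocta-2,6-dienal F2. Pinnick oxidation (NaClO2, NaH2PO4, 2-methyl-2-butene, t-BuOH/H2O) gives (2E,6E)-8-acetoxy-2,6-dimethylocta-2,6-dienoic acid F3. Hydrogenation with Ru(OAc)2[(R)-H8-BINAP] (H2, MeOH) gives (2R,6E)-8-acetoxy-2,6-dimethyloct-6-enoic acid F4. BH3·SMe2 (THF, −10 °C) reduces the acid faster than the ester or the trisubstituted alkene and returns 5.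

**Step 5 (C–H borylation and Suzuki coupling).** Borylation may give some C2 isomer, and the 2-furyl boronate may protodeboronate before coupling. The fallback fixes the regiochemistry with a halide instead of a C–H activation; it sets out from 5 (with 2) and comes back at 10, replacing steps 4 and 5. Zn dust and LiCl in THF convert 2 into (furan-3-ylmethyl)zinc chloride F5. Negishi coupling with commercial methyl 5-bromofuran-3-carboxylate (COC(=O)c1coc(Br)c1; Pd(OAc)2, SPhos, THF, 25 °C) gives methyl 5-(furan-3-ylmethyl)furan-3-carboxylate F6. LiAlH4 (Et2O, 0 °C) gives [5-(furan-3-ylmethyl)furan-3-yl]methanol F7, and SOCl2 with pyridine gives 4-(chloromethyl)-2-(furan-3-ylmethyl)furan F8. Mg in THF gives {[5-(furan-3-ylmethyl)furan-3-yl]methyl}magnesium chloride F9, which is coupled under Li2CuCl4 catalysis with the alkoxide 7 (made from 5 and MeMgCl) to give 10 directly.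

## Further compounds

F1 | step 8 | (6R,10E)-13-[5-(furan-3-ylmethyl)furan-3-yl]-6,10-dimethyltridec-10-en-4-yn-3-one | CCC(=O)C#C[C@H](C)CCC/C(C)=C/CCc1coc(Cc2ccoc2)c1
F2 | step 3 | (2E,6E)-8-acetoxy-2,6-dimethylocta-2,6-dienal | O=C/C(C)=C/CC/C(C)=C/COC(C)=O
F3 | step 3 | (2E,6E)-8-acetoxy-2,6-dimethylocta-2,6-dienoic acid | OC(=O)/C(C)=C/CC/C(C)=C/COC(C)=O
F4 | step 3 | (2R,6E)-8-acetoxy-2,6-dimethyloct-6-enoic acid | OC(=O)[C@H](C)CCC/C(C)=C/COC(C)=O
F5 | step 5 | (furan-3-ylmethyl)zinc chloride | Cl[Zn]Cc1ccoc1
F6 | step 5 | methyl 5-(furan-3-ylmethyl)furan-3-carboxylate | COC(=O)c1coc(Cc2ccoc2)c1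
F7 | step 5 | [5-(furan-3-ylmethyl)furan-3-yl]methanol | OCc1coc(Cc2ccoc2)c1
F8 | step 5 | 4-(chloromethyl)-2-(furan-3-ylmethyl)furan | ClCc1coc(Cc2ccoc2)c1
F9 | step 5 | {[5-(furan-3-ylmethyl)furan-3-yl]methyl}magnesium chloride | Cl[Mg]Cc1coc(Cc2ccoc2)c1
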